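The data were computed for substances that don't exist; the scatter is artificial.

Friday's run charged twice the substrate of Saturday's run, yet Saturday's first 120 min made target at 1.93 mM h⁻¹ and Friday's first 2.50 h at 2.17 mM h⁻¹, faster than Saturday's by a factor of only 1.12. Each rate is the mean of target gained and substrate lost.

all flasks: salt in the second phase 33.6 mM; spent carrier 1.4 mM

|  | substrate | remark | volume of the second phase over the first |
|---|---|---|---|
| Saturday's | 28 mM | the very flask that is asked about, followed so far |  |
| Friday's | 56 mM | run made earlier |  |
| flask | 28 mM |  | 1.0 |

Saturday's run (percent of the substrate charged)

| time / min | target / % | substrate / % |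
|---|---|---|
| 8.00 | 2.2 | 98.2 |
| 15.0 | 0 | 98.1 |
| 25.0 | 2.8 | 97.2 |
| 40.0 | 2.5 | 95.9 |
| 60.0 | 5.2 | 95.6 |
| 120 | 13.3 | 85.7 |

Friday's run (percent of the substrate charged)

| time / h | target / % | substrate / % |
|---|---|---|
| 2.50 | 11.4 | 92.0 |
| 5.00 | 17.8 | 80.6 |
| 8.00 | 26.7 | 74.5 |
| 10.0 | 30.8 | 69.7 |
| 12.0 | 35.4 | 64.8 |
| 15.0 | 38.0 | 61.2 |

(each reading ± 1 percentage point)

- charges count per volume of the first phase; a concentration in a rate is the amount of a species over the volume of its own phase; every rate counts per litre of the first phase
- the earlier runs hold the two phases in the same ratio of volumes as the flask asked about
- no earlier run changes the charge of spent carrier; that part of a forecast is a guess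
- no earlier run changes the charge of salt in the second phase; that part of a forecast is a guess

- apparent order in spent carrier when 20% of the substrate are converted (percent change of the rate of making target for one percent more spent carrier charged)
- apparent order in salt in the second phase when 20% of the substrate are converted (percent change of the rate of making target for one percent more salt in the second phase charged)

We take one round of the catalyst as two legs in series, whose times add like resistances: spent carrier exchanging with salt in the second phase, then fresh carrier attacking substrate. The round time, the inverse turnover frequency, is carrier charged over rate: 0.725 h on Saturday, 0.644 h on Friday.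

Turn the substrate first. Doubling it halves the attack leg, so on Saturday that leg is twice the difference, 0.161 h, a correction to the 0.564 h left for exchange, which is longer than it. Being a difference of close readings, it is a rough reading.

Turn the carrier next: more carrier means more rounds of the same length, so we expect order 1.

Turn the salt last. At 20% conversion in the flask about as much salt as substrate has gone, so one percent more charged is 1.20 percent more left; we call this the lever. The exchange leg then stretches by that factor and the attack leg by 1.25, giving 0.771 as the fraction of the round spent in exchange, the exchange share. Our order in salt is this share times the lever, 0.925.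

The forecast gives 0.95 for carrier against our 1, and 0.17 for salt against our 0.925, holding that “the carrier is mostly in the QY form”, QY being fresh carrier.

The flask gives 1.0 for spent carrier and 0.71 for salt in the second phase.

    spent carrier + salt in the second phase ⇌ fresh carrier + spent salt in the second phase (K = 2.40, k = 1.20 M⁻¹ min⁻¹)
    substrate + fresh carrier → target + spent carrier (k = 2.20 M⁻¹ min⁻¹)
    fresh carrier ⇌ dormant form (K = 0.360, k = 0.00160 min⁻¹)

At 1.50 h the flask holds 58.9% of its catalyst as spent carrier, 37.0% as fresh carrier and 4.07% as dormant form. Dividing the flask's order in salt by the lever gives an exchange share of 0.596, lower than our 0.771. Stretching the two legs by salt left and substrate left, that share puts the rate at a converted fraction of 0.7 at 0.441 of the rate at 20%, and the flask, reaching that conversion at 19.4 h, stands at 0.34.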